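## Retrosynthetic overview
1. C5–prenyl bond (made last): lespeflorin C5 ⇒ the 4-O-(1,1-dimethylallyl) ether of the unprenylated ketone. An aromatic Claisen shift through a dearomatised ring A cyclohexadienone turns the tertiary ether into the linear prenyl group; C3 is blocked by methyl.
2. Aryl O–C bond: this ether ⇒ unprenylated α-hydroxydihydrochalcone + tert-butyl 1,1-dimethylallyl carbonate (Tsuji–Trost reaction at the most acidic phenol, no protecting groups).
3. Key step, aryl–C(=O) bond: the ketone ⇒ C2v-symmetric 2-methylresorcinol + unprotected (S)-3-(4-hydroxyphenyl)lactic acid. One acylation at either of the two equivalent ring positions breaks the symmetry. It also brings in the whole C9 arm with the carbinol centre already in place (the target centre is S).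
4. Rings: none is formed; both benzene rings are bought.

Assumption: 2-methylresorcinol 1, (S)-3-(4-hydroxyphenyl)lactic acid 2 (the acid of the L-tyrosine series) and tert-butyl 2-methylbut-3-en-2-yl carbonate 3 are all taken as catalogue chemicals.

## Route

Step 1
Reactants: 1 2-methylresorcinol; 2 (S)-3-(4-hydroxyphenyl)lactic acid
Product: 5 (2S)-1-(2,4-dihydroxy-3-methylphenyl)-2-hydroxy-3-(4-hydroxyphenyl)propan-1-one, via difluoroboron chelate 4 (not isolated)
Conditions: BF3·OEt2 (8 equiv, neat), 1 (1.5 equiv), N2, 65–70 °C, 2 h; then ice/H2O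
Reagents that add atoms: none
Why: Proposed new method: BF3 first locks the α-hydroxy acid as its five-membered difluoroboron chelate 4, which masks the carbinol oxygen as an electron-poor B–O bond (no self-esterification, no CO loss from the acyl donor) and makes the carboxyl carbon a mixed-anhydride-type electrophile that attacks one of the two homotopic positions C4/C6 of the C2v-symmetric arene 1 (only one regioisomer is possible, and the new hydrogen-bonded ketone deactivates the ring against a second acylation), while the stereocentre is a spectator carried over unchanged from 2; the closest known reaction type is the BF3·OEt2-mediated Nencki-type Friedel–Crafts acylation (O-acylation/Fries pathway) of resorcinols with free hydroxyphenylacetic and hydroxyphenylpropionic acids, and Lewis-acid Friedel–Crafts acylations with chiral α-heteroatom-substituted acyl donors are known to keep their configuration.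

Step 2
Reactants: 5 (2S)-1-(2,4-dihydroxy-3-methylphenyl)-2-hydroxy-3-(4-hydroxyphenyl)propan-1-one; 3 tert-butyl 2-methylbut-3-en-2-yl carbonate
Product: 6 (2S)-2-hydroxy-1-[2-hydroxy-3-methyl-4-(2-methylbut-3-en-2-yloxy)phenyl]-3-(4-hydroxyphenyl)propan-1-one
Conditions: 3 (1.0 equiv), Pd(PPh3)4 (5 mol %), THF, 0–5 °C, 3 h; short neutral Al2O3 plug
Reagents that add atoms: none
Why: In this Tsuji–Trost O-allylation zerovalent palladium ionises 3 with loss of CO2, the tert-butoxide released deprotonates only the most acidic OH (the 4-OH para to the ketone lies about two pKa units below the ring B phenol, the 2-OH is tied up in a hydrogen bond, and the carbinol is not acidic), and at low temperature this phenoxide attacks the more substituted allyl terminus to give the kinetic tertiary ether without touching the stereocentre.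

Step 3
Reactants: 6 (2S)-2-hydroxy-1-[2-hydroxy-3-methyl-4-(2-methylbut-3-en-2-yloxy)phenyl]-3-(4-hydroxyphenyl)propan-1-one
Product: 8 lespeflorin C5 [(2S)-1-[2,4-dihydroxy-3-methyl-5-(3-methylbut-2-en-1-yl)phenyl]-2-hydroxy-3-(4-hydroxyphenyl)propan-1-one], via cyclohexadienone 7 (not isolated)
Conditions: PhMe (0.05 M), N2, 110 °C, 3 h
Reagents that add atoms: none
Why: In this aromatic Claisen rearrangement the [3,3] shift breaks the aromaticity of ring A and inverts the allyl unit, so the 1,1-dimethylallyl ether delivers the linear prenyl group to C5 in dienone 7 (its ring stereocentre is transient and is erased on tautomerisation to the phenol), migration to the methyl-blocked C3 is reversible and drains back, and the neutral medium leaves the (S)-carbinol untouched.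

## Compound list
1 | 2-methylresorcinol (2-methylbenzene-1,3-diol) | Cc1c(O)cccc1O | starting material
2 | (S)-3-(4-hydroxyphenyl)lactic acid [(2S)-2-hydroxy-3-(4-hydroxyphenyl)propanoic acid] | OC(=O)[C@@H](O)Cc1ccc(O)cc1 | starting material
3 | tert-butyl 2-methylbut-3-en-2-yl carbonate | CC(C)(C)OC(=O)OC(C)(C)C=C | starting material
4 | five-membered O,O-difluoroboron chelate of 2 (boron bound to the carbinol O and to the carboxyl C=O, (S) centre unchanged) | OC1=[O+][B-](F)(F)O[C@H]1Cc2ccc(O)cc2 | intermediate
5 | (2S)-1-(2,4-dihydroxy-3-methylphenyl)-2-hydroxy-3-(4-hydroxyphenyl)propan-1-one | Cc1c(O)ccc(C(=O)[C@@H](O)Cc2ccc(O)cc2)c1O | intermediate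
6 | (2S)-2-hydroxy-1-[2-hydroxy-3-methyl-4-(2-methylbut-3-en-2-yloxy)phenyl]-3-(4-hydroxyphenyl)propan-1-one | C=CC(C)(C)Oc1ccc(C(=O)[C@@H](O)Cc2ccc(O)cc2)c(O)c1C | intermediate
7 | 3-hydroxy-4-[(2S)-2-hydroxy-3-(4-hydroxyphenyl)propanoyl]-2-methyl-6-(3-methylbut-2-en-1-yl)cyclohexa-2,4-dien-1-one (both epimers at ring C6) | CC(C)=CCC1C=C(C(=O)[C@@H](O)Cc2ccc(O)cc2)C(O)=C(C)C1=O | intermediate
8 | lespeflorin C5, (2S)-1-[2,4-dihydroxy-3-methyl-5-(3-methylbut-2-en-1-yl)phenyl]-2-hydroxy-3-(4-hydroxyphenyl)propan-1-one | CC(C)=CCc1cc(C(=O)[C@@H](O)Cc2ccc(O)cc2)c(O)c(C)c1O | target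

Total step count: 3.
Longest linear sequence: 3 steps (1 or 2 → 5 → 6 → 8).

## Steps most likely to fail

**Step 1 (highest risk).**
- What can go wrong: partial racemisation through a boron enediolate at 65–70 °C, CO loss from the α-oxygenated acyl donor, or oligoester formation. The ee of 5 is checked by chiral HPLC.
- Fallback: it reverses the polarity (aryl anion plus amide in place of arene plus acyl electrophile), sets out from 1 and 2, and comes back at 5.
- Protect 1 with MOMCl and i-Pr2NEt in CH2Cl2 to give 1,3-bis(methoxymethoxy)-2-methylbenzene F1.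
- Lithiate the ring ortho to one of the two equivalent OMOM groups (n-BuLi, TMEDA, THF, 0 °C) to give [2,4-bis(methoxymethoxy)-3-methylphenyl]lithium F2.
- Convert 2 with MeNHOMe·HCl, EDC·HCl, HOBt and N-methylmorpholine into (2S)-2-hydroxy-3-(4-hydroxyphenyl)-N-methoxy-N-methylpropanamide F3.
- Neutralise the two OH groups of the amide with i-PrMgCl (2 equiv). Add the aryllithium at −78 °C and quench with NH4Cl. This gives (2S)-1-[2,4-bis(methoxymethoxy)-3-methylphenyl]-2-hydroxy-3-(4-hydroxyphenyl)propan-1-one F4.
- Remove both MOM groups with HCl in MeOH at 40 °C to reach 5. No prenyl group is present at this stage, so the acid does no harm.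

**Step 2.**
- What can go wrong: the good aryloxide leaving group lets the tertiary ether re-ionise and drift to the linear ether, and some ring B phenol may be alkylated.
- Fallback: it replaces palladium allyl chemistry by copper-catalysed propargylic substitution followed by semi-hydrogenation, sets out from 5, and comes back at 6.
- Treat 5 with 3-chloro-3-methylbut-1-yne, CuCl2 (1 mol %) and DBU (1.05 equiv) in MeCN at 0 °C. This gives (2S)-2-hydroxy-1-[2-hydroxy-3-methyl-4-(2-methylbut-3-yn-2-yloxy)phenyl]-3-(4-hydroxyphenyl)propan-1-one F5.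
- Reduce the alkyne with H2 (1 atm) over Pd/CaCO3 poisoned with Pb(OAc)2, with quinoline, in EtOAc to reach 6. No other C=C bond is present at this stage.

**Step 3.**
- What can go wrong: thermal loss of isoprene from the tertiary ether back to 5, or erosion of ee at 110 °C.
- Fallback: it replaces the pericyclic step by an ionic, ion-pair [1,3] shift on a solid acid at room temperature, sets out from 5, and comes back at 8.
- Alkylate the acidic 4-OH of 5 with prenyl bromide and K2CO3 (1.0 equiv) in acetone. This gives (2S)-2-hydroxy-1-[2-hydroxy-3-methyl-4-(3-methylbut-2-en-1-yloxy)phenyl]-3-(4-hydroxyphenyl)propan-1-one F6.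
- Stir it with Montmorillonite K10 clay (idealised Al2Si4O10(OH)2·nH2O) in CH2Cl2 at 0 °C to rt. The prenyl cation collapses onto the only free ortho position, C5, and gives 8.

Further compounds
F1 | step 1 | 1,3-bis(methoxymethoxy)-2-methylbenzene | COCOc1cccc(OCOC)c1C
F2 | step 1 | [2,4-bis(methoxymethoxy)-3-methylphenyl]lithium | [Li]c1ccc(OCOC)c(C)c1OCOC
F3 | step 1 | (2S)-2-hydroxy-3-(4-hydroxyphenyl)-N-methoxy-N-methylpropanamide | CON(C)C(=O)[C@@H](O)Cc1ccc(O)cc1
F4 | step 1 | (2S)-1-[2,4-bis(methoxymethoxy)-3-methylphenyl]-2-hydroxy-3-(4-hydroxyphenyl)propan-1-one | COCOc1ccc(C(=O)[C@@H](O)Cc2ccc(O)cc2)c(OCOC)c1C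
F5 | step 2 | (2S)-2-hydroxy-1-[2-hydroxy-3-methyl-4-(2-methylbut-3-yn-2-yloxy)phenyl]-3-(4-hydroxyphenyl)propan-1-one | C#CC(C)(C)Oc1ccc(C(=O)[C@@H](O)Cc2ccc(O)cc2)c(O)c1C
F6 | step 3 | (2S)-2-hydroxy-1-[2-hydroxy-3-methyl-4-(3-methylbut-2-en-1-yloxy)phenyl]-3-(4-hydroxyphenyl)propan-1-one | CC(C)=CCOc1ccc(C(=O)[C@@H](O)Cc2ccc(O)cc2)c(O)c1C
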